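(The readings are simulated from invented constants, and the scatter is random.)

Time on the clock tells me little until I count it in turnovers: target made per catalyst charged.

| flask | substrate | reagent | free catalyst | remark | time |
|---|---|---|---|---|---|
| north-west | 0.10 M | 0.070 M | 16 mM | run made earlier |  |
| west | 0.10 M | 0.11 M | 16 mM | run made earlier |  |
| south | 0.20 M | 0.050 M | 16 mM | run made earlier |  |
| flask | 0.10 M | 0.0500 M | 16 mM |  | 80 min |

| run | time / min | target / % | catalyst intermediate A / % | substrate / % |
|---|---|---|---|---|
| north-west | 3.00 | 6.3 | 5.8 | 78.8 |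
| north-west | 10.0 | 13.8 | 7.6 | 71.1 |
| north-west | 20.0 | 21.4 | 7.3 | 62.9 |
| north-west | 30.0 | 26.4 | 6.9 | 59.9 |
| north-west | 40.0 | 31.2 | 6.9 | 53.5 |
| north-west | 50.0 | 35.8 | 7.8 | 49.6 |
| north-west | 60.0 | 38.1 | 7.8 | 47.1 |
| west | 3.00 | 4.5 | 3.9 | 78.7 |
| west | 10.0 | 14.6 | 4.2 | 67.4 |
| west | 20.0 | 24.7 | 4.0 | 60.3 |
| west | 30.0 | 29.3 | 5.6 | 52.3 |
| west | 40.0 | 34.6 | 6.5 | 48.5 |
| west | 50.0 | 40.2 | 6.4 | 46.4 |
| west | 60.0 | 43.1 | 6.0 | 40.8 |
| south | 6.00 | 4.3 | 6.1 | 87.0 |
| south | 15.0 | 9.1 | 4.4 | 83.2 |
| south | 30.0 | 14.2 | 6.7 | 78.9 |
| south | 50.0 | 15.1 | 6.9 | 76.4 |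
| south | 60.0 | 17.6 | 5.1 | 74.9 |

(scatter of a reading: 1 percentage point)

- the reaction counts as stopped when no species that holds the substrate changes by six tenths of a point or more over the second half of the time

* the state of affairs at 80 min: stopped, and by what, or still going (all of the substrate has reacted / the reagent has run out first / forward and back rates have come level / no working catalyst is left / it is still moving)
* target at 80 min, in percent of the substrate charged
* catalyst intermediate A at 80 min, in percent of the substrate charged

The flask looks nearly like the north-west run, with the same substrate and free catalyst but less reagent. I assume that each turnover takes one reagent, so I reckon a reagent budget, the turnovers that the reagent charge can pay for: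

reagent budget = c(reagent)/c(free catalyst) = 0.0500 M / 16 mM = 3.12

Reagent is the limiting reagent of the flask, at 0.0500 M against 0.10 M of substrate, so the budget caps target at 50.0%. The north-west run has a larger budget, 4.38, and had made 2.38 turnovers by 60.0 min. The flask therefore stands under a lower cap. The south run has the flask's budget but twice the substrate, so what follows is a rough estimate; I extend its last stretch:

turnover rate = (c(target) at 60.0 min − c(target) at 30.0 min)/c(free catalyst)/elapsed time = 0.0142 min⁻¹

turnovers at 80 min = 2.20 + 0.284 = 2.48

My reckoning for the flask is thus 39.7% target, and 2.48 stays below the budget, so I call it still moving.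

The forecast also says it is still moving, “target should still rise”, but its 31% of target is lower than mine. It gives 10.5% of catalyst intermediate A.

The flask gives: it is still moving, 35.8% of target and 11.3% of catalyst intermediate A, so my 39.7% of target was too high.

    substrate + free catalyst → catalyst intermediate A (k = 0.520 M⁻¹ s⁻¹)
    reagent + catalyst intermediate A ⇌ catalyst intermediate B (K = 16.0 M⁻¹, k = 0.650 M⁻¹ s⁻¹)
    catalyst intermediate B ⇌ by-product + catalyst intermediate C (K = 0.0120 M, k = 0.460 s⁻¹)
    catalyst intermediate C ⇌ free catalyst + target (K = 0.0220 M, k = 0.00640 s⁻¹)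
    2 catalyst intermediate C → spent catalyst (k = 0.0880 M⁻¹ s⁻¹)

That target is 2.24 turnovers of the flask's budget of 3.12, and the largest change of a share over the second half of the time is 8.3 percentage points. By 800 min the flask reaches 47.5% of target and 13.5% of catalyst intermediate A, with 0.0227% of its reagent remaining. That is 2.97 turnovers against 2.24, so at 80 min the flask has not come to rest.

The neighbour with 0.030 M of reagent has a budget of 1.88, which caps target at 30.0%. It gives 25.7%, or 1.61 turnovers, with 7.5% of its reagent remaining.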